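**Assumption:** the target is treated as the open 2-hydroxy-5-ketone drawn in the SMILES (no transannular hemiketal). Positions use germacrane numbering: lactone O on C8, C7 bonded to C11(=C13H2)–C12(=O), C6 isobutyrate, C5 ketone, C4 methyl, C2 OH, C10 Me/OH, C9 angelate. The target is 2S,4S,6S,7R,8R,9S,10S.

## Retrosynthetic overview

1. Target ⇐ C2–O desilylation and C9 angeloylation of a macrocyclic diol that already carries the C6 isobutyrate.
2. Key disconnection C6–C7: the ten-membered ring is closed last, onto the pre-formed lactone, by a Cr-electrocatalytic intramolecular allylation of a C5/C6 keto-aldehyde by a C8-substituted 3-(bromomethyl)butenolide; this sets C6 and C7.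
3. Lactone ring (formed first): indium Barbier addition of ethyl 2-(bromomethyl)acrylate to a C8 α-hydroxy aldehyde (sets C8), then selenium-mediated transposition to the allylic bromide.
4. Chain: C5–C6 by dithiane acylation of a γ-lactone, C2–C3 by Fukuyama coupling, C2 by 1,3-syn reduction, C1–C10 by chelation-controlled thioester aldol (sets C10).
5. Chiral pool: (S)-glycerate acetonide supplies C9 and (S)-Roche ester supplies C4; C10, C2, C8, C7 and C6 are set by substrate control.

## Route

**Step 1**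
Reactants: 1, methyl (4S)-2,2-dimethyl-1,3-dioxolane-4-carboxylate
Product: 2, 1-[(4S)-2,2-dimethyl-1,3-dioxolan-4-yl]ethan-1-one
Conditions: MeNH(OMe)·HCl, iPrMgCl, THF, −20 °C; then MeMgBr, 0 °C (one pot)
Reagents that add atoms: methylmagnesium bromide, C[Mg]Br
Why: In situ Weinreb amide formation followed by Weinreb ketone synthesis stops at the methyl ketone through the chelated tetrahedral intermediate; the C9 stereocentre is bought and no new one is formed.

**Step 2**
Reactants: 2, 1-[(4S)-2,2-dimethyl-1,3-dioxolan-4-yl]ethan-1-one; 3, S-ethyl ethanethioate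
Product: 4, S-ethyl (3S)-3-[(4S)-2,2-dimethyl-1,3-dioxolan-4-yl]-3-hydroxybutanethioate
Conditions: 3, LiHMDS, Et2O–toluene, −78 °C; MgBr2·OEt2; then 2 (pre-complexed with MgBr2·OEt2), −78 °C
Reagents that add atoms: S-ethyl ethanethioate (3), CCSC(C)=O
Why: Chelation-controlled (Cram-chelate) aldol addition of the magnesium thioester enolate: Mg bridges the ketone and the α-dioxolane oxygen and the enolate attacks anti to C8, giving the 9,10-syn tertiary alcohol (C10 = S).

**Step 3**
Reactants: 5, methyl (2S)-3-hydroxy-2-methylpropanoate ((S)-Roche ester)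
Product: 6, methyl (2R)-3-iodo-2-methylpropanoate
Conditions: I2, PPh3, imidazole, CH2Cl2, 0 °C → rt
Reagents that add atoms: iodine, II
Why: Appel iodination of the primary alcohol; the stereocentre (future C4) is not involved, and the descriptor changes only because of CIP priorities.

**Step 4**
Reactants: 4, S-ethyl (3S)-3-[(4S)-2,2-dimethyl-1,3-dioxolan-4-yl]-3-hydroxybutanethioate; 6, methyl (2R)-3-iodo-2-methylpropanoate
Product: 7, methyl (2S,6S)-6-[(4S)-2,2-dimethyl-1,3-dioxolan-4-yl]-6-hydroxy-2-methyl-4-oxoheptanoate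
Conditions: 6, activated Zn dust (TMSCl, BrCH2CH2Br), DMF, rt (3 equiv alkylzinc iodide); then 4, PdCl2(PPh3)2 (5 mol%), toluene–DMF, rt
Reagents that add atoms: methyl (2R)-3-iodo-2-methylpropanoate (6), COC(=O)[C@@H](C)CI
Why: Fukuyama thioester–organozinc coupling gives the ketone under neutral conditions that tolerate the free tertiary alcohol, ester and acetonide; the Roche stereocentre is β to zinc and configurationally stable.

**Step 5**
Reactants: 7, methyl (2S,6S)-6-[(4S)-2,2-dimethyl-1,3-dioxolan-4-yl]-6-hydroxy-2-methyl-4-oxoheptanoate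
Product: 8, (3S,5S)-5-{(2S)-2-[(4S)-2,2-dimethyl-1,3-dioxolan-4-yl]-2-hydroxypropyl}-3-methyloxolan-2-one (cis-lactone)
Conditions: Et2BOMe, THF–MeOH (4:1), −78 °C; NaBH4; AcOH quench, MeOH azeotrope; then PPTS, CH2Cl2, rt
Reagents that add atoms: none
Why: Narasaka–Prasad 1,3-syn reduction through the boron chelate of the C10 hydroxyl (larger C9 substituent equatorial) sets C2 = S, and the γ-hydroxy ester then lactonises to the cis-2,4-disubstituted lactone, which masks C2–OH.

**Step 6**
Reactants: 8, the cis-lactone; 9, 1,3-dithiane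
Product: 10, (2S,4S,6S)-1-(1,3-dithian-2-yl)-6-[(4S)-2,2-dimethyl-1,3-dioxolan-4-yl]-4,6-dihydroxy-2-methylheptan-1-one
Conditions: 9, n-BuLi, THF, −30 °C (3.2 equiv 2-lithio-1,3-dithiane); then 8, −78 → −40 °C; NH4Cl
Reagents that add atoms: 1,3-dithiane (9), C1CSCSC1
Why: Corey–Seebach acyl substitution on the lactone forms the C5–C6 bond; the 2-acyl-dithiane product is deprotonated in situ, which prevents over-addition and shields C4 from enolisation.

**Step 7**
Reactants: 10, the dihydroxy acyl-dithiane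
Product: 11, (2S,4S,6S)-4-[(tert-butyldiphenylsilyl)oxy]-1-(1,3-dithian-2-yl)-6-[(4S)-2,2-dimethyl-1,3-dioxolan-4-yl]-6-hydroxy-2-methylheptan-1-one
Conditions: TBDPSCl, imidazole, DMAP (cat.), DMF, rt
Reagents that add atoms: tert-butyl(chloro)diphenylsilane, CC(C)(C)[Si](Cl)(c1ccccc1)c1ccccc1
Why: Silyl ether formation is selective for the secondary C2–OH because the tertiary C10–OH is inert under these conditions.

**Step 8**
Reactants: 11, the TBDPS ether
Product: 12, (3S,5S,7S,8S)-5-[(tert-butyldiphenylsilyl)oxy]-7,8,9-trihydroxy-1,1-dimethoxy-3,7-dimethylnonan-2-one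
Conditions: PhI(O2CCF3)2, MeOH–CH2Cl2, 0 °C; then PPTS, MeOH, 40 °C
Reagents that add atoms: methanol, CO
Why: Oxidative dithiane-to-dimethyl-acetal exchange (Stork–Zhao) gives an oxidant-stable α-keto acetal, and PPTS/MeOH transacetalisation then removes the terminal acetonide while TBDPS survives.

**Step 9**
Reactants: 12, the triol acetal
Product: 13, (2R,3S,5S,7S)-5-[(tert-butyldiphenylsilyl)oxy]-2,3-dihydroxy-9,9-dimethoxy-3,7-dimethyl-8-oxononanal
Conditions: TEMPO (10 mol%), PhI(OAc)2, CH2Cl2, rt; used crude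
Reagents that add atoms: none
Why: Oxoammonium (TEMPO/BAIB) oxidation is selective for the primary C8 alcohol over the secondary C9 and tertiary C10 hydroxyls; the descriptor change at C9 is a CIP effect only.

**Step 10**
Reactants: 13, the α-hydroxy aldehyde; 14, ethyl 2-(bromomethyl)prop-2-enoate
Product: 15, (5R)-5-[(1S,2S,4S,6S)-4-[(tert-butyldiphenylsilyl)oxy]-1,2-dihydroxy-8,8-dimethoxy-2,6-dimethyl-7-oxooctyl]-3-methylideneoxolan-2-one
Conditions: In powder, 14, THF–H2O (1:1), rt; then TsOH (cat.), CH2Cl2, rt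
Reagents that add atoms: ethyl 2-(bromomethyl)prop-2-enoate (14), CCOC(=O)C(=C)CBr
Why: Indium-mediated aqueous Barbier allylation of a free α-hydroxy aldehyde is chelation-controlled and gives the 8,9-syn diol (C8 = R); the hydroxy ester closes to the five-membered lactone, and the hindered C5 ketone is not attacked.

**Step 11**
Reactants: 15, the α-methylene lactone
Product: 16, (5R)-3-(bromomethyl)-5-[(1S,2S,4S,6S)-4-[(tert-butyldiphenylsilyl)oxy]-1,2-dihydroxy-8,8-dimethoxy-2,6-dimethyl-7-oxooctyl]furan-2(5H)-one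
Conditions: PhSeBr, MeCN, rt; then 30% H2O2, NaHCO3, THF, 0 °C → rt
Reagents that add atoms: phenylselenenyl bromide, Br[Se]c1ccccc1 (Br retained)
Why: Selenobromination of the acrylate-type alkene places Se on C11 and Br on C13, and selenoxide syn-elimination then goes away from the bromine-bearing carbon toward C7–H (Sharpless-type allylic halide synthesis), giving the endocyclic allylic bromide without touching C8.

**Step 12**
Reactants: 16, the bromomethyl butenolide acetal
Product: 17, (3S,5S,7S,8S)-8-[(2R)-4-(bromomethyl)-5-oxo-2,5-dihydrofuran-2-yl]-5-[(tert-butyldiphenylsilyl)oxy]-7,8-dihydroxy-3,7-dimethyl-2-oxooctanal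
Conditions: TFA–H2O (9:1), CH2Cl2, 0 °C; toluene azeotrope, 4 Å MS; used at once
Reagents that add atoms: water, O
Why: Acid hydrolysis of the α-keto acetal releases the C6 aldehyde; the primary allylic bromide, butenolide and TBDPS ether tolerate brief cold aqueous acid.

**Step 13**
Reactants: 17, the keto-aldehyde bromide; 18, 2-methylpropanoic anhydride
Product: 19, (3aR,4S,6S,8S,10S,11S,11aR)-8-[(tert-butyldiphenylsilyl)oxy]-10,11-dihydroxy-6,10-dimethyl-3-methylidene-2,5-dioxododecahydrocyclodeca[b]furan-4-yl 2-methylpropanoate (germacrane numbering: 6-OiBu, 9-OH, 10-OH, 2-OTBDPS)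
Conditions: CrCl2 (20 mol%), 18 (1.5 equiv), n-Bu4NBF4 (0.1 M), DMF–THF, 4 Å MS, undivided cell, Al anode, Ni-foam cathode, held at the Cr(III)/Cr(II) wave (about −1.0 V vs Ag/AgCl, 2.5 F mol−1), 17 added by syringe pump over 8 h (final 2 mM), rt
Reagents that add atoms: 2-methylpropanoic anhydride (18), CC(C)C(=O)OC(=O)C(C)C
Why: Proposed new method: cathodically regenerated Cr(II) converts the C13–Br bond into an η1-allyl-Cr(III) at C13, which adds to the tethered C6 aldehyde through a six-membered chair (Zimmerman–Traxler) transition state; the ring-locked alkene (C8 trans to C13) enforces the anti C6/C7 relationship (6S), bond formation at C7 on the face opposite C9 gives the trans-fused lactone (7R), and the metal alkoxide is acylated by 18, which installs the isobutyrate and frees Cr(III) for re-reduction; the closest known reactions are stoichiometric CrCl2 intramolecular Barbier/NHK closures of germacranolide rings, anti-selective Cr-mediated additions of 3-(bromomethyl)butenolides to aldehydes and Cr-catalytic electroreductive allylation with a sacrificial anode, none of which has been shown as an electrocatalytic macrocyclisation with a butenolide allyl donor and acylative turnover.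

**Step 14**
Reactants: 19, the macrocyclic diol isobutyrate; 20, (2Z)-2-methylbut-2-enoic acid (angelic acid)
Product: 21, (3aR,4S,6S,8S,10S,11S,11aR)-8-[(tert-butyldiphenylsilyl)oxy]-10-hydroxy-6,10-dimethyl-3-methylidene-4-[(2-methylpropanoyl)oxy]-2,5-dioxododecahydrocyclodeca[b]furan-11-yl (2Z)-2-methylbut-2-enoate
Conditions: 20, 2,4,6-trichlorobenzoyl chloride, Et3N, toluene, rt; then 19, DMAP, toluene, 60 °C
Reagents that add atoms: angelic acid (20), C/C=C(/C)C(=O)O
Why: Yamaguchi esterification through the pre-formed mixed anhydride acylates the only free secondary hydroxyl (C9) without Z→E isomerisation of the angelate; the tertiary C10–OH does not react.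

**Step 15**
Reactants: 21, the TBDPS-protected target
Product: 22, (3aR,4S,6S,8S,10S,11S,11aR)-8,10-dihydroxy-6,10-dimethyl-3-methylidene-4-[(2-methylpropanoyl)oxy]-2,5-dioxododecahydrocyclodeca[b]furan-11-yl (2Z)-2-methylbut-2-enoate
Conditions: HF·pyridine, pyridine–THF, 0 °C → rt
Reagents that add atoms: none
Why: Buffered fluoride cleaves the silyl ether to free C2–OH under non-basic conditions that the two esters, the α-acyloxy ketone and the α-methylene lactone tolerate.

## Compound list

1 | methyl (4S)-2,2-dimethyl-1,3-dioxolane-4-carboxylate | COC(=O)[C@@H]1COC(C)(C)O1 | starting material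
2 | 1-[(4S)-2,2-dimethyl-1,3-dioxolan-4-yl]ethan-1-one | CC(=O)[C@@H]1COC(C)(C)O1 | intermediate
3 | S-ethyl ethanethioate | CCSC(C)=O | starting material
4 | S-ethyl (3S)-3-[(4S)-2,2-dimethyl-1,3-dioxolan-4-yl]-3-hydroxybutanethioate | CCSC(=O)C[C@](C)(O)[C@@H]1COC(C)(C)O1 | intermediate
5 | methyl (2S)-3-hydroxy-2-methylpropanoate | COC(=O)[C@@H](C)CO | starting material
6 | methyl (2R)-3-iodo-2-methylpropanoate | COC(=O)[C@@H](C)CI | intermediate
7 | methyl (2S,6S)-6-[(4S)-2,2-dimethyl-1,3-dioxolan-4-yl]-6-hydroxy-2-methyl-4-oxoheptanoate | COC(=O)[C@@H](C)CC(=O)C[C@](C)(O)[C@@H]1COC(C)(C)O1 | intermediate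
8 | (3S,5S)-5-{(2S)-2-[(4S)-2,2-dimethyl-1,3-dioxolan-4-yl]-2-hydroxypropyl}-3-methyloxolan-2-one | C[C@H]1C[C@@H](C[C@](C)(O)[C@@H]2COC(C)(C)O2)OC1=O | intermediate
9 | 1,3-dithiane | C1CSCSC1 | starting material
10 | (2S,4S,6S)-1-(1,3-dithian-2-yl)-6-[(4S)-2,2-dimethyl-1,3-dioxolan-4-yl]-4,6-dihydroxy-2-methylheptan-1-one | O=C(C1SCCCS1)[C@@H](C)C[C@H](O)C[C@](C)(O)[C@@H]2COC(C)(C)O2 | intermediate
11 | (2S,4S,6S)-4-[(tert-butyldiphenylsilyl)oxy]-1-(1,3-dithian-2-yl)-6-[(4S)-2,2-dimethyl-1,3-dioxolan-4-yl]-6-hydroxy-2-methylheptan-1-one | O=C(C1SCCCS1)[C@@H](C)C[C@H](O[Si](c1ccccc1)(c1ccccc1)C(C)(C)C)C[C@](C)(O)[C@@H]2COC(C)(C)O2 | intermediate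
12 | (3S,5S,7S,8S)-5-[(tert-butyldiphenylsilyl)oxy]-7,8,9-trihydroxy-1,1-dimethoxy-3,7-dimethylnonan-2-one | COC(OC)C(=O)[C@@H](C)C[C@H](O[Si](c1ccccc1)(c1ccccc1)C(C)(C)C)C[C@](C)(O)[C@@H](O)CO | intermediate
13 | (2R,3S,5S,7S)-5-[(tert-butyldiphenylsilyl)oxy]-2,3-dihydroxy-9,9-dimethoxy-3,7-dimethyl-8-oxononanal | COC(OC)C(=O)[C@@H](C)C[C@H](O[Si](c1ccccc1)(c1ccccc1)C(C)(C)C)C[C@](C)(O)[C@@H](O)C=O | intermediate
14 | ethyl 2-(bromomethyl)prop-2-enoate | CCOC(=O)C(=C)CBr | starting material
15 | (5R)-5-[(1S,2S,4S,6S)-4-[(tert-butyldiphenylsilyl)oxy]-1,2-dihydroxy-8,8-dimethoxy-2,6-dimethyl-7-oxooctyl]-3-methylideneoxolan-2-one | C=C1C(=O)O[C@H](C1)[C@H](O)[C@@](C)(O)C[C@@H](O[Si](c2ccccc2)(c2ccccc2)C(C)(C)C)C[C@H](C)C(=O)C(OC)OC | intermediate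
16 | (5R)-3-(bromomethyl)-5-[(1S,2S,4S,6S)-4-[(tert-butyldiphenylsilyl)oxy]-1,2-dihydroxy-8,8-dimethoxy-2,6-dimethyl-7-oxooctyl]furan-2(5H)-one | O=C1O[C@H](C=C1CBr)[C@H](O)[C@@](C)(O)C[C@@H](O[Si](c2ccccc2)(c2ccccc2)C(C)(C)C)C[C@H](C)C(=O)C(OC)OC | intermediate
17 | (3S,5S,7S,8S)-8-[(2R)-4-(bromomethyl)-5-oxo-2,5-dihydrofuran-2-yl]-5-[(tert-butyldiphenylsilyl)oxy]-7,8-dihydroxy-3,7-dimethyl-2-oxooctanal | O=C1O[C@H](C=C1CBr)[C@H](O)[C@@](C)(O)C[C@@H](O[Si](c2ccccc2)(c2ccccc2)C(C)(C)C)C[C@H](C)C(=O)C=O | intermediate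
18 | 2-methylpropanoic anhydride | CC(C)C(=O)OC(=O)C(C)C | starting material
19 | (3aR,4S,6S,8S,10S,11S,11aR)-8-[(tert-butyldiphenylsilyl)oxy]-10,11-dihydroxy-6,10-dimethyl-3-methylidene-2,5-dioxododecahydrocyclodeca[b]furan-4-yl 2-methylpropanoate | C=C1C(=O)O[C@@H]2[C@@H]1[C@H](OC(=O)C(C)C)C(=O)[C@@H](C)C[C@H](O[Si](c3ccccc3)(c3ccccc3)C(C)(C)C)C[C@](C)(O)[C@H]2O | intermediate
20 | (2Z)-2-methylbut-2-enoic acid (angelic acid) | C/C=C(/C)C(=O)O | starting material
21 | (3aR,4S,6S,8S,10S,11S,11aR)-8-[(tert-butyldiphenylsilyl)oxy]-10-hydroxy-6,10-dimethyl-3-methylidene-4-[(2-methylpropanoyl)oxy]-2,5-dioxododecahydrocyclodeca[b]furan-11-yl (2Z)-2-methylbut-2-enoate | C=C1C(=O)O[C@@H]2[C@@H]1[C@H](OC(=O)C(C)C)C(=O)[C@@H](C)C[C@H](O[Si](c3ccccc3)(c3ccccc3)C(C)(C)C)C[C@](C)(O)[C@H]2OC(=O)/C(C)=C\C | intermediate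
22 | (3aR,4S,6S,8S,10S,11S,11aR)-8,10-dihydroxy-6,10-dimethyl-3-methylidene-4-[(2-methylpropanoyl)oxy]-2,5-dioxododecahydrocyclodeca[b]furan-11-yl (2Z)-2-methylbut-2-enoate | C=C1C(=O)O[C@@H]2[C@@H]1[C@H](OC(=O)C(C)C)C(=O)[C@@H](C)C[C@H](O)C[C@](C)(O)[C@H]2OC(=O)/C(C)=C\C | target

## Summary

Total steps: 15. Longest linear sequence: 14 (steps 1, 2, 4–15 from compound 1).

Steps most likely to fail:

1. **Step 13 (proposed new electrocatalytic macrocyclisation).** Risks are oligomerisation, direct cathodic reduction of the 1,2-dicarbonyl, cis- instead of trans-fused closure, and slow acylative turnover. Fallback with known chemistry: move the ring closure to C7–C8, using a stoichiometric CrCl2 intramolecular Barbier/NHK allylation of a C8 aldehyde by an acyclic C6-acyloxy 2-(bromomethyl)enoate (the established way to close germacranolide ten-membered rings), with C6 introduced beforehand.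

2. **Step 11 (selenobromination and selenoxide elimination on an electron-poor alkene).** Addition may be slow or the elimination may go the wrong way. Fallback: build the handle by a different sequence from aldehyde 13: lithium ethyl propiolate addition, Lindlar reduction and lactonisation to the unsubstituted butenolide, Morita–Baylis–Hillman hydroxymethylation with formaldehyde, then Appel bromination.

3. **Step 2 (chelation control at C10 with a dioxolane α-oxygen).** Felkin addition would give the C10 epimer. Fallback: take C10 from the chiral pool instead, by alkylating the Seebach dioxolanone of lactic acid (self-regeneration of stereocentres) to fix the quaternary carbinol, then add the C9–C8 unit by chelation-controlled addition to the derived α-alkoxy aldehyde.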